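The synthesis rests on one retrosynthetic bond, C4–C9, which folds the ten-membered carbocycle into a cis-decalin (ring A: C1–C4, C9, C10; ring B: C4–C9). The feature exploited is the 1,3-relationship between the Z C4=C5 double bond and the oxygen-bearing C9. These are what a Grob fragmentation of a C9-ol C5-sulfonate leaves behind. In one operation the key step cuts the ring-fusion bond, releases the cyclodecene, fixes the Z geometry and unmasks a C9 ketone. Its precursor is a cis-fused decalin with a free tertiary C9–OH, an equatorial C5 mesylate and C1, C3, C6, C7 and C10 already set. It is assembled from (S)-carvone and a malic-acid-derived keto aldehyde by aldol addition and SmI2 pinacol closure.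

Key step: step 16

Remark on numbering: germacrane numbers are kept for every intermediate. C6 is the lactone O–CH, C4=C5 the alkene with its methyl on C4, C3 and C1 carbinols, C10 the methyl carbinol, C9 the ester carbinol, and C7 carries C11–C13. In the decalins, β is the face of the C4 methyl group and α the opposite face.

Assumption: (R)-α-hydroxy-γ-butyrolactone, a chiral-pool compound of the (R)-malic acid series, is taken as purchasable.

Design of the fragmentation substrate:
- The tertiary C10–O carries TES rather than a smaller silyl group. This slows O-to-O silyl migration to the neighbouring C9 alkoxide, and the group also survives the later steps and steers the C9 reduction.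
- The C5 configuration is made by ketone reduction, not by epoxide opening at a neopentyl carbon.
- The chair–chair form with C3 axial on ring B is the one that keeps C5–OMs, C6–O and the C7 side chain equatorial. The flipped form would place C5–OMs, the C7 side chain and C10 in a triaxial array.

Step 1
Reactants: 1 (S)-carvone
Product: 2 (S)-10-chlorocarvone
Conditions: Ca(OCl)2, solid CO2, CH2Cl2/H2O, 0 °C
Reagents that add atoms: calcium hypochlorite, [Ca+2].[O-]Cl.[O-]Cl
Why: Ene-type allylic chlorination by hypochlorous acid attacks only the electron-rich 1,1-disubstituted side-chain alkene, so the electron-poor enone and the C7 stereocentre stay untouched.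

Step 2
Reactants: 2 (S)-10-chlorocarvone
Product: 4 (S)-10-hydroxycarvone, via allylic acetate 3 (not isolated)
Conditions: KOAc, NaI (cat.), DMF, 60 °C; then MeOH, K2CO3 (cat.), rt
Reagents that add atoms: potassium acetate, [K+].CC(=O)[O-]
Why: SN2 displacement of a primary allylic chloride by acetate followed by base-catalysed transesterification is routine and involves no stereocentre.

Step 3
Reactants: 4 (S)-10-hydroxycarvone
Product: 5 (S)-10-(tert-butyldimethylsilyloxy)carvone
Conditions: TBSCl, imidazole, CH2Cl2, rt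
Reagents that add atoms: tert-butyldimethylsilyl chloride, CC(C)(C)[Si](C)(C)Cl
Why: Standard silyl ether protection of a primary allylic alcohol gives a group that tolerates the later enolate, SmI2, osmium, hydride and alkoxide steps.

Step 4
Reactants: 6 (R)-α-hydroxy-γ-butyrolactone
Product: 7 (3R)-3-(tert-butyldimethylsilyloxy)oxolan-2-one
Conditions: TBSCl, imidazole, DMF, rt
Reagents that add atoms: tert-butyldimethylsilyl chloride, CC(C)(C)[Si](C)(C)Cl
Why: Routine silyl ether formation leaves the chiral-pool stereocentre untouched, and this centre becomes C1 with the configuration required in the target.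

Step 5
Reactants: 7 (3R)-3-(tert-butyldimethylsilyloxy)oxolan-2-one
Product: 9 (3R)-3-(tert-butyldimethylsilyloxy)-5-hydroxypentan-2-one, via lithium hemiketal alkoxide 8 (not isolated)
Conditions: MeLi (1.0 equiv), THF, −78 °C; then AcOH, −78 °C
Reagents that add atoms: methyllithium, [Li]C
Why: Mono-addition of an organolithium to a γ-lactone stops at the tetrahedral alkoxide 8 at low temperature, so the methyl ketone (C10, C14) appears only after the cold quench and C1 is not enolised.

Step 6
Reactants: 9 (3R)-3-(tert-butyldimethylsilyloxy)-5-hydroxypentan-2-one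
Product: 10 (3R)-3-(tert-butyldimethylsilyloxy)-4-oxopentanal
Conditions: Dess–Martin periodinane, CH2Cl2, 0 °C to rt; used crude
Reagents that add atoms: none
Why: Dess–Martin oxidation is non-basic, so the primary alcohol becomes the C3 aldehyde without β-elimination of the silyloxy group or epimerisation at C1.

Step 7
Reactants: 5 (S)-10-(tert-butyldimethylsilyloxy)carvone; 10 (3R)-3-(tert-butyldimethylsilyloxy)-4-oxopentanal
Product: 13 (2S,5R)-2-[(1S,3R)-3-(tert-butyldimethylsilyloxy)-1-hydroxy-4-oxopentyl]-5-[3-(tert-butyldimethylsilyloxy)prop-1-en-2-yl]-2-methylcyclohex-3-en-1-one, via potassium dienolate 11 (not isolated), via titanium dienolate 12 (not isolated)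
Conditions: KOtBu (1.1 equiv), THF, −20 °C; ClTi(OiPr)3, −78 °C; then 10, −78 °C; aq. NH4Cl
Reagents that add atoms: none
Why: Equilibrating γ-deprotonation gives the linear thermodynamic dienolate, whose titanium form adds at its α-carbon (deconjugative aldol) to the aldehyde in preference to the ketone of 10 through a Zimmerman–Traxler chair, with C4 set by pseudoaxial attack on the half-chair that keeps the C7 side chain pseudoequatorial (new chain cis to it) and C3 set by the closed transition state that puts the hydroxyl syn to the C4 methyl.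

Step 8
Reactants: 13 aldol adduct
Product: 14 C3 triethylsilyl ether of 13
Conditions: TESOTf, 2,6-lutidine, CH2Cl2, −78 °C
Reagents that add atoms: triethylsilyl triflate, CC[Si](CC)(CC)OS(=O)(=O)C(F)(F)F
Why: A silyl triflate with a hindered pyridine base silylates the congested C3 carbinol at low temperature (silyl ether protection), which blocks retro-aldol cleavage and hydroxyl-directed ketone reduction in the next step.

Step 9
Reactants: 14 diketone
Product: 15 cis-decalin-9β,10β-diol (4β-Me; 10α-Me; 1α-OTBS; 3α-OTES; 7α side chain; C5=C6)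
Conditions: SmI2 (2.5 equiv), t-BuOH (2 equiv), THF, −78 to 0 °C
Reagents that add atoms: none
Why: The intramolecular ketone–ketone pinacol coupling (six-membered closure) starts at the more easily reduced α-silyloxy methyl ketone, the α-face tether at C4 reaches C9 from that face (cis fusion, C9–OH β), and chelation of both oxygens by trivalent samarium gives the cis-diol (C10–OH β, methyl α) with the new C10–O anti to the C1 silyloxy group.

Step 10
Reactants: 15 cis-decalin-9β,10β-diol
Product: 16 C10 triethylsilyl ether with free 9β-OH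
Conditions: TESOTf (1.1 equiv), 2,6-lutidine, CH2Cl2, −78 to −40 °C
Reagents that add atoms: triethylsilyl triflate, CC[Si](CC)(CC)OS(=O)(=O)C(F)(F)F
Why: C10–OH has a methyl and a methine neighbour whereas the ring-fusion C9–OH lies between two fully substituted carbons, so one equivalent of reagent should silylate C10–OH only (selective silyl ether formation).

Step 11
Reactants: 16 decalin alkene with free 9β-OH
Product: 18 5β,6β,9β-triol, via cyclic osmate ester 17 (not isolated)
Conditions: OsO4 (1.0 equiv), TMEDA (1.1 equiv), CH2Cl2, −78 °C; then aq. Na2SO3, THF, reflux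
Reagents that add atoms: osmium tetroxide, O=[Os](=O)(=O)=O
Why: In this hydrogen-bond-directed syn-dihydroxylation the OsO4·TMEDA complex is held by the β-oriented homoallylic C9–OH and delivered to the β face of C5=C6, which is also the open face because C3 and the C7 side chain shield the α face, so the ring alkene is preferred over the remote side-chain alkene and C6–O is set as in the target.

Step 12
Reactants: 18 5β,6β,9β-triol
Product: 19 6β-OTBS-5β,9β-diol
Conditions: TBSOTf (1.05 equiv), 2,6-lutidine, CH2Cl2, −78 °C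
Reagents that add atoms: tert-butyldimethylsilyl triflate, CC(C)(C)[Si](C)(C)OS(=O)(=O)C(F)(F)F
Why: The equatorial C6–OH is far more accessible than the axial neopentyl-type C5–OH and the tertiary C9–OH, so selective mono-silylation is expected.

Step 13
Reactants: 19 6β-OTBS-5β,9β-diol
Product: 20 C5 ketone (9β-hydroxy-5-one)
Conditions: Dess–Martin periodinane, CH2Cl2, 0 °C to rt
Reagents that add atoms: none
Why: Dess–Martin oxidation converts the only secondary alcohol into the ketone under non-basic conditions that avoid retro-aldol opening of the β-hydroxy ketone and leave the equatorial C6 centre unchanged.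

Step 14
Reactants: 20 C5 ketone
Product: 21 5α,9β-diol (equatorial C5–OH)
Conditions: Me4NBH(OAc)3, MeCN/AcOH, −30 °C
Reagents that add atoms: none
Why: In the Evans–Saksena reduction the acetoxyborohydride binds to the axial C9–OH and delivers hydride to the β face of C5, which is also the face not blocked by the axial C3, giving the anti-1,3-diol and hence the equatorial 5α-alcohol.

Step 15
Reactants: 21 5α,9β-diol
Product: 22 cis-decalin C9-ol C5α-mesylate
Conditions: MsCl, Et3N, CH2Cl2, 0 °C
Reagents that add atoms: methanesulfonyl chloride, CS(=O)(=O)Cl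
Why: Sulfene-type mesylation reacts only with the secondary C5–OH because the tertiary C9–OH is inert, and triethylamine is too weak a base to start the fragmentation.

Step 16
Reactants: 22 cis-decalin C9-ol C5α-mesylate
Product: 24 (4Z)-cyclodecenone (C9 ketone), via potassium C9 alkoxide 23 (not isolated)
Conditions: KOtBu (1.3 equiv), THF, 0 °C
Reagents that add atoms: none
Why: KOtBu deprotonates the only free hydroxyl to give 23, whose oxygen lone pair forms the C9 carbonyl while the C4–C9 σ bond becomes the C4=C5 π bond and mesylate leaves C5 in one concerted Grob (Wharton-type) fragmentation of a 1,3-diol monosulfonate, a reaction well established for decalin-1,3-diol monosulfonates giving cyclodecenones. No ring is closed by bond formation: the ten-membered carbocycle appears because the bond shared by rings A and B is cut, so its size is dictated by the bicycle and no dilution is needed. No stereocentre is created (C4, C5 and C9 are erased; C1, C3, C6, C7 and C10 are untouched), and the alkene geometry follows only from the 4β-methyl/5α-mesylate relationship, because in the antiperiplanar C9–C4–C5–O array C3 sits gauche to C6 and the methyl gauche to H5, which maps onto the Z alkene. The selectivity needed is fragmentation over oxetane formation, 1,2-shift or E2, and it is secured by the ring B chair, which is held by the equatorial C5, C6 and C7 substituents so that the equatorial mesylate is aligned with C4–C9 and has no antiperiplanar hydrogen. C1–O, C3–O and C10–O are silylated, so no second alkoxide can cleave C3–C4 or trigger a retro-aldol of the product, and the strain of the crowded ring A is released in the transition state.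

Step 17
Reactants: 24 (4Z)-cyclodecenone
Product: 25 (9S)-alcohol
Conditions: (R)-1-methyl-3,3-diphenyltetrahydro-1H,3H-pyrrolo[1,2-c][1,3,2]oxazaborole (20 mol %), catecholborane, toluene, −78 to −40 °C; MeOH, pH 7 buffer
Reagents that add atoms: none
Why: The Corey–Bakshi–Shibata reduction distinguishes the fully substituted C10 flank from the C8 methylene flank, so the (R)-catalyst should give the 9S alcohol, which is the same sense as a Felkin–Anh/Cornforth arrangement with the C10–OTES bond turned away from the carbonyl, and catecholborane at low temperature leaves the alkenes alone.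

Step 18
Reactants: 25 (9S)-alcohol; 26 angelic acid
Product: 28 C9 angelate (penta-silyl ether), via mixed anhydride 27 (not isolated)
Conditions: 26, 2,4,6-trichlorobenzoyl chloride, Et3N, toluene, rt; then 25, 80 °C
Reagents that add atoms: none
Why: Yamaguchi-type mixed-anhydride esterification run without a nucleophilic catalyst acylates hindered secondary alcohols with angelic acid without Z-to-E isomerisation and with retention at C9.

Step 19
Reactants: 28 C9 angelate (penta-silyl ether)
Product: 29 pentaol (1,3,6,10,12-pentahydroxy 9-angelate)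
Conditions: HF·pyridine, pyridine/THF, 0 °C to rt
Reagents that add atoms: none
Why: Fluoride-mediated cleavage of all five silyl ethers under buffered, mildly acidic conditions avoids acyl migration, ester cleavage and angelate isomerisation.

Step 20
Reactants: 29 pentaol
Product: 32 target CNP0493102.1, via hydroxy enal 30 (not isolated), via lactol 31 (not isolated)
Conditions: 2,2,6,6-tetramethylpiperidin-1-oxyl (TEMPO, 20 mol %), PhI(OAc)2 (2.5 equiv), CH2Cl2, rt
Reagents that add atoms: none
Why: Oxoammonium oxidation is selective for the primary allylic alcohol, the enal 30 is captured by the neighbouring C6–OH as lactol 31, and this is oxidised on to the trans-fused α-methylene-γ-lactone (oxidative lactonisation), while the hindered secondary and the tertiary hydroxyls react much more slowly.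

Compound list

1 | (S)-carvone | CC1=CC[C@@H](CC1=O)C(=C)C | starting material
2 | (S)-10-chlorocarvone, (5S)-5-(3-chloroprop-1-en-2-yl)-2-methylcyclohex-2-en-1-one | CC1=CC[C@@H](CC1=O)C(=C)CCl | intermediate
3 | (S)-10-acetoxycarvone | CC1=CC[C@@H](CC1=O)C(=C)COC(C)=O | intermediate
4 | (S)-10-hydroxycarvone | CC1=CC[C@@H](CC1=O)C(=C)CO | intermediate
5 | (S)-10-(tert-butyldimethylsilyloxy)carvone | CC1=CC[C@@H](CC1=O)C(=C)CO[Si](C)(C)C(C)(C)C | intermediate
6 | (R)-α-hydroxy-γ-butyrolactone, (3R)-3-hydroxyoxolan-2-one | O=C1OCC[C@H]1O | starting material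
7 | (3R)-3-(tert-butyldimethylsilyloxy)oxolan-2-one | O=C1OCC[C@H]1O[Si](C)(C)C(C)(C)C | intermediate
8 | lithium (3R)-3-(tert-butyldimethylsilyloxy)-2-methyloxolan-2-olate | [Li+].[O-]C1(C)OCC[C@H]1O[Si](C)(C)C(C)(C)C | intermediate
9 | (3R)-3-(tert-butyldimethylsilyloxy)-5-hydroxypentan-2-one | OCC[C@@H](O[Si](C)(C)C(C)(C)C)C(C)=O | intermediate
10 | (3R)-3-(tert-butyldimethylsilyloxy)-4-oxopentanal | O=CC[C@@H](O[Si](C)(C)C(C)(C)C)C(C)=O | intermediate
11 | potassium linear (C9=C4, C5=C6) dienolate of 5 | [K+].[O-]C1=C(C)C=C[C@@H](C1)C(=C)CO[Si](C)(C)C(C)(C)C | intermediate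
12 | triisopropoxytitanium linear dienolate of 5 | CC(C)O[Ti](OC(C)C)(OC(C)C)OC1=C(C)C=C[C@@H](C1)C(=C)CO[Si](C)(C)C(C)(C)C | intermediate
13 | aldol adduct, (2S,5R)-2-[(1S,3R)-3-(TBSO)-1-hydroxy-4-oxopentyl]-5-[3-(TBSO)prop-1-en-2-yl]-2-methylcyclohex-3-en-1-one | C=C(CO[Si](C)(C)C(C)(C)C)[C@H]1C=C[C@@](C)([C@@H](O)C[C@@H](O[Si](C)(C)C(C)(C)C)C(C)=O)C(=O)C1 | intermediate
14 | C3 triethylsilyl ether of 13 (C9,C10-diketone) | C=C(CO[Si](C)(C)C(C)(C)C)[C@H]1C=C[C@@](C)([C@@H](O[Si](CC)(CC)CC)C[C@@H](O[Si](C)(C)C(C)(C)C)C(C)=O)C(=O)C1 | intermediate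
15 | cis-decalin-9β,10β-diol: 4β-Me, 10α-Me, 1α-OTBS, 3α-OTES, 7α-[3-(TBSO)prop-1-en-2-yl], C5=C6 | C=C(CO[Si](C)(C)C(C)(C)C)[C@H]1C=C[C@@]2(C)[C@@H](O[Si](CC)(CC)CC)C[C@@H](O[Si](C)(C)C(C)(C)C)[C@](C)(O)[C@@]2(O)C1 | intermediate
16 | 10β-OTES derivative of 15, 9β-OH free | C=C(CO[Si](C)(C)C(C)(C)C)[C@H]1C=C[C@@]2(C)[C@@H](O[Si](CC)(CC)CC)C[C@@H](O[Si](C)(C)C(C)(C)C)[C@](C)(O[Si](CC)(CC)CC)[C@@]2(O)C1 | intermediate
17 | cyclic 5β,6β-osmate ester of 16 (hexavalent osmium), TMEDA adduct | C=C(CO[Si](C)(C)C(C)(C)C)[C@H]1[C@@H]3O[Os](=O)(=O)O[C@@H]3[C@@]2(C)[C@@H](O[Si](CC)(CC)CC)C[C@@H](O[Si](C)(C)C(C)(C)C)[C@](C)(O[Si](CC)(CC)CC)[C@@]2(O)C1.CN(C)CCN(C)C | intermediate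
18 | 5β,6β,9β-triol | C=C(CO[Si](C)(C)C(C)(C)C)[C@H]1[C@H](O)[C@H](O)[C@@]2(C)[C@@H](O[Si](CC)(CC)CC)C[C@@H](O[Si](C)(C)C(C)(C)C)[C@](C)(O[Si](CC)(CC)CC)[C@@]2(O)C1 | intermediate
19 | 6β-OTBS-5β,9β-diol | C=C(CO[Si](C)(C)C(C)(C)C)[C@H]1[C@H](O[Si](C)(C)C(C)(C)C)[C@H](O)[C@@]2(C)[C@@H](O[Si](CC)(CC)CC)C[C@@H](O[Si](C)(C)C(C)(C)C)[C@](C)(O[Si](CC)(CC)CC)[C@@]2(O)C1 | intermediate
20 | 6β-OTBS-9β-hydroxy-5-ketone | C=C(CO[Si](C)(C)C(C)(C)C)[C@H]1[C@H](O[Si](C)(C)C(C)(C)C)C(=O)[C@@]2(C)[C@@H](O[Si](CC)(CC)CC)C[C@@H](O[Si](C)(C)C(C)(C)C)[C@](C)(O[Si](CC)(CC)CC)[C@@]2(O)C1 | intermediate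
21 | 6β-OTBS-5α,9β-diol (C5–OH equatorial) | C=C(CO[Si](C)(C)C(C)(C)C)[C@H]1[C@H](O[Si](C)(C)C(C)(C)C)[C@@H](O)[C@@]2(C)[C@@H](O[Si](CC)(CC)CC)C[C@@H](O[Si](C)(C)C(C)(C)C)[C@](C)(O[Si](CC)(CC)CC)[C@@]2(O)C1 | intermediate
22 | fragmentation precursor: cis-decalin 9β-ol 5α-mesylate (4β-Me, 6β-OTBS, 7α side chain, 1α-OTBS, 3α-OTES, 10β-OTES, 10α-Me) | C=C(CO[Si](C)(C)C(C)(C)C)[C@H]1[C@H](O[Si](C)(C)C(C)(C)C)[C@@H](OS(C)(=O)=O)[C@@]2(C)[C@@H](O[Si](CC)(CC)CC)C[C@@H](O[Si](C)(C)C(C)(C)C)[C@](C)(O[Si](CC)(CC)CC)[C@@]2(O)C1 | intermediate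
23 | potassium C9 alkoxide of 22 | [K+].C=C(CO[Si](C)(C)C(C)(C)C)[C@H]1[C@H](O[Si](C)(C)C(C)(C)C)[C@@H](OS(C)(=O)=O)[C@@]2(C)[C@@H](O[Si](CC)(CC)CC)C[C@@H](O[Si](C)(C)C(C)(C)C)[C@](C)(O[Si](CC)(CC)CC)[C@@]2([O-])C1 | intermediate
24 | fragmentation product: (4Z)-germacra-4,11(13)-dien-9-one with 1-OTBS, 3-OTES, 6-OTBS, 10-OTES, 12-OTBS; C1, C3, C6, C7, C10 as in the target | C=C(CO[Si](C)(C)C(C)(C)C)[C@H]1[C@H](O[Si](C)(C)C(C)(C)C)/C=C(/C)[C@@H](O[Si](CC)(CC)CC)C[C@@H](O[Si](C)(C)C(C)(C)C)[C@](C)(O[Si](CC)(CC)CC)C(=O)C1 | intermediate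
25 | (9S)-alcohol from 24 | C=C(CO[Si](C)(C)C(C)(C)C)[C@H]1[C@H](O[Si](C)(C)C(C)(C)C)/C=C(/C)[C@@H](O[Si](CC)(CC)CC)C[C@@H](O[Si](C)(C)C(C)(C)C)[C@](C)(O[Si](CC)(CC)CC)[C@@H](O)C1 | intermediate
26 | angelic acid, (Z)-2-methylbut-2-enoic acid | C/C=C(/C)C(=O)O | starting material
27 | angelic 2,4,6-trichlorobenzoic mixed anhydride | C/C=C(/C)C(=O)OC(=O)c1c(Cl)cc(Cl)cc1Cl | intermediate
28 | C9 angelate of 25 | C=C(CO[Si](C)(C)C(C)(C)C)[C@H]1[C@H](O[Si](C)(C)C(C)(C)C)/C=C(/C)[C@@H](O[Si](CC)(CC)CC)C[C@@H](O[Si](C)(C)C(C)(C)C)[C@](C)(O[Si](CC)(CC)CC)[C@@H](OC(=O)/C(C)=C\C)C1 | intermediate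
29 | pentaol: 9-angeloyloxy-(4Z)-germacra-4,11(13)-diene-1,3,6,10,12-pentaol | C=C(CO)[C@H]1[C@H](O)/C=C(/C)[C@@H](O)C[C@@H](O)[C@](C)(O)[C@@H](OC(=O)/C(C)=C\C)C1 | intermediate
30 | C12 enal (1,3,6,10-tetraol) | C=C(C=O)[C@H]1[C@H](O)/C=C(/C)[C@@H](O)C[C@@H](O)[C@](C)(O)[C@@H](OC(=O)/C(C)=C\C)C1 | intermediate
31 | 12,6-lactol (C12 epimers) | C=C1C(O)O[C@@H]2/C=C(/C)[C@@H](O)C[C@@H](O)[C@](C)(O)[C@@H](OC(=O)/C(C)=C\C)C[C@@H]12 | intermediate
32 | CNP0493102.1, (1R,3S,4Z,6R,7S,9S,10S)-9-angeloyloxy-1,3,10-trihydroxygermacra-4,11(13)-dien-12,6-olide | C=C1C(=O)O[C@@H]2/C=C(/C)[C@@H](O)C[C@@H](O)[C@](C)(O)[C@@H](OC(=O)/C(C)=C\C)C[C@@H]12 | target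

Total step count: 20. Longest linear sequence: 17 (steps 1–3 and 7–20, from (S)-carvone).

Steps most likely to fail

1. Step 16 (key step).
   - Risk: the crowded ring A may twist ring B out of its chair. Fragmentation then slows, and intramolecular displacement of the mesylate by the alkoxide or silyl migration from C10–O to C9–O takes over.
   - Fallback: the same C4–C9 bond is cut by a retro-aldol instead of a sulfonate fragmentation. It sets out from 20. One equivalent of KHMDS at −78 °C in the presence of N-(5-chloropyridin-2-yl)bis(trifluoromethanesulfonimide) converts the β-hydroxy ketone into its alkoxide. This opens by retro-aldol cleavage to the ten-membered C4=C5 enolate, in which the equatorial methyl, nearly eclipsed with the C5 carbonyl, ends cis to oxygen and C3 ends cis to C6. The enolate is trapped as the enol triflate F3. Reduction of the C–O bond with Pd(OAc)2/PPh3, HCO2H and Bu3N in DMF proceeds with retention of alkene geometry and comes back to the route at 24.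

2. Step 7.
   - Risk: equilibration to the linear dienolate may be incomplete, so that reaction goes through the cross-conjugated enolate. Proton transfer to the hindered nucleophile, reversal of the aldol, or poor facial selectivity at C4 are also possible.
   - Fallback: the C9=C4 enolate is made regiospecifically by conjugate addition. It sets out from 5 and 10. iBu2AlSePh (from iBu2AlH and PhSeSePh) adds to C5 of 5 anti to the side chain. The aluminium enolate is captured by 10 anti to selenium through a closed transition state, giving the β-phenylseleno aldol F1. H2O2 oxidises it to the selenoxide F2. Because C4 is quaternary, F2 can undergo syn elimination only towards C6, and this comes back to the route at 13.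

3. Step 11.
   - Risk: chemoselectivity may be lost through osmylation of the unhindered side-chain alkene, or the chelated osmate may hydrolyse sluggishly.
   - Fallback: the competing alkene is removed temporarily instead of relying on reagent delivery. It sets out from 16. One equivalent of pyridinium tribromide at −78 °C adds bromine to the more nucleophilic 1,1-disubstituted alkene to give the side-chain dibromide F4. Catalytic OsO4 with N-methylmorpholine N-oxide then dihydroxylates C5=C6 from the sterically open β face to give the dibromo triol F5. Zinc dust with NH4Cl in EtOH restores the side-chain alkene and comes back to the route at 18.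

Further compounds

F1 | step 7 | 5β-phenylseleno aldol (saturated C5–C6 analogue of 13) | C=C(CO[Si](C)(C)C(C)(C)C)[C@H]1C[C@H]([Se]c2ccccc2)[C@@](C)([C@@H](O)C[C@@H](O[Si](C)(C)C(C)(C)C)C(C)=O)C(=O)C1
F2 | step 7 | selenoxide of F1 | C=C(CO[Si](C)(C)C(C)(C)C)[C@H]1C[C@H]([Se](=O)c2ccccc2)[C@@](C)([C@@H](O)C[C@@H](O[Si](C)(C)C(C)(C)C)C(C)=O)C(=O)C1
F3 | step 16 | ten-membered C9 ketone C5 enol triflate (C3 cis to C6) | C=C(CO[Si](C)(C)C(C)(C)C)[C@H]1[C@H](O[Si](C)(C)C(C)(C)C)/C(OS(=O)(=O)C(F)(F)F)=C(/C)[C@@H](O[Si](CC)(CC)CC)C[C@@H](O[Si](C)(C)C(C)(C)C)[C@](C)(O[Si](CC)(CC)CC)C(=O)C1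
F4 | step 11 | C11,C13-dibromide of 16 (C11 epimers) | BrCC(Br)(CO[Si](C)(C)C(C)(C)C)[C@H]1C=C[C@@]2(C)[C@@H](O[Si](CC)(CC)CC)C[C@@H](O[Si](C)(C)C(C)(C)C)[C@](C)(O[Si](CC)(CC)CC)[C@@]2(O)C1
F5 | step 11 | C11,C13-dibromo-5β,6β,9β-triol | BrCC(Br)(CO[Si](C)(C)C(C)(C)C)[C@H]1[C@H](O)[C@H](O)[C@@]2(C)[C@@H](O[Si](CC)(CC)CC)C[C@@H](O[Si](C)(C)C(C)(C)C)[C@](C)(O[Si](CC)(CC)CC)[C@@]2(O)C1
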